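**Strategy.** The benzoxepine is disconnected at the C5–C5a aryl–alkenyl bond. The para relationship between the ring oxygen O1 (on C9a) and the C7 hydroxyl marks the benzene ring as the product of a dienone–phenol (quinol ether) rearrangement. In one acid-promoted operation a 1-oxaspiro[5.5]undecadienone loses its PMB group, the alkenyl carbon C5 shifts from the spiro carbon to the neighbouring ring CH, the six-membered oxane becomes the seven-membered oxepine, and the arene with its C7/C9 hydroxyls is formed. The spiro ether comes from 1,2-addition of a chiral 2-lithioallyl alkoxide to a 2-alkoxy-3-methylbenzoquinone, in situ angeloylation and 6-exo epoxide opening, which sets C2 by inversion.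

Key step: step 8

Assumption: 2-bromoacrolein (6), the Ipc2B(allyl) solution (7), angelic anhydride (13) and the D-fructose-derived epoxidation ketone are taken as purchasable; 15–18 are carried as mixtures of epimers at the quaternary ring carbon, which becomes aromatic in step 8.

Step 1
Reactants: 1 2-methylresorcinol (3 equiv); 2 4-methoxybenzyl chloride
Product: 3 3-[(4-methoxybenzyl)oxy]-2-methylphenol
Conditions: K2CO3, acetone, reflux; excess 1 recovered
Reagents that add atoms: 4-methoxybenzyl chloride (2), COc1ccc(CCl)cc1
Why: Williamson etherification of a symmetric diol, in which the excess of 1 should keep bis-alkylation low.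

Step 2
Reactants: 3 mono-PMB ether; 4 Fremy's salt
Product: 5 2-[(4-methoxybenzyl)oxy]-3-methyl-1,4-benzoquinone
Conditions: (KSO3)2NO (2.2 equiv), KH2PO4, acetone/H2O, rt
Reagents that add atoms: potassium nitrosodisulfonate (4), [K+].[K+].[O]N(S(=O)(=O)[O-])S(=O)(=O)[O-]
Why: Teuber oxidation of a phenol with a free para position should give the p-quinone, placing the new carbonyl next to the PMB-oxy carbon.

Step 3
Reactants: 6 2-bromoacrolein; 7 (−)-B-allyldiisopinocampheylborane (the antipode built from (−)-α-pinene)
Product: 8 (3R)-2-bromohexa-1,5-dien-3-ol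
Conditions: Et2O, −78 °C; then 3 M NaOH, 30% H2O2, rt
Reagents that add atoms: (−)-Ipc2B(allyl) (7), C=CCB([C@H]1C[C@H]2C[C@H](C2(C)C)[C@@H]1C)[C@H]1C[C@H]2C[C@H](C2(C)C)[C@@H]1C
Why: Brown allylboration through a closed chair transition state, in which the (−)-α-pinene-derived reagent should deliver allyl to the Re face of the aldehyde and so set the (R)-carbinol that becomes C4.

Step 4
Reactants: 8 (3R)-2-bromohexa-1,5-dien-3-ol; 9 2-methyl-2-butene
Product: 10 (3R)-2-bromo-6-methylhepta-1,5-dien-3-ol
Conditions: Grubbs II (5 mol %), 2-methyl-2-butene (excess), CH2Cl2, 40 °C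
Reagents that add atoms: 2-methyl-2-butene (9), CC=C(C)C
Why: Olefin cross-metathesis of the terminal alkene installs the prenyl-type alkene, while the electron-poor 1,1-disubstituted vinyl bromide should not engage the ruthenium carbene.

Step 5
Reactants: 10 (3R)-2-bromo-6-methylhepta-1,5-dien-3-ol; 11 Oxone
Product: 12 (2R)-3-bromo-1-[(2R)-3,3-dimethyloxiran-2-yl]but-3-en-2-ol
Conditions: D-fructose-derived Shi ketone (0.3 equiv), Oxone, K2CO3, Bu4NHSO4, MeCN/DMM/aq. buffer (pH 10.5), 0 °C; Et3N-deactivated silica
Reagents that add atoms: potassium peroxymonosulfate (11), [K+].[O-]S(=O)(=O)OO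
Why: Shi asymmetric epoxidation, in which the chiral dioxirane should attack only the electron-rich trisubstituted alkene and, through the spiro transition state, give the (R)-epoxide under reagent control.

Step 6
Reactants: 12 epoxy alcohol; 5 quinone; 13 angelic anhydride
Product: 16 quinol angelate (epimers at the ring carbinol carbon), via dilithio alkenyl alkoxide 14 (not isolated), via dilithium quinol dialkoxide 15 (not isolated)
Conditions: t-BuLi (3.0 equiv), THF, −78 °C; cannulate into 5, THF, −78 °C; then 13 (1.1 equiv), −78 → −30 °C; aq. NH4Cl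
Reagents that add atoms: angelic anhydride (13), C/C=C(/C)C(=O)OC(=O)/C(C)=C\C
Why: Bromine–lithium exchange on the lithium alkoxide gives a 2-lithioallyl alkoxide that should add 1,2 to the more electrophilic quinone carbonyl (the one not in vinylogous-ester conjugation with the PMB-oxy group), after which the less hindered secondary alkoxide is acylated in situ so that no free C4 hydroxyl ever faces the dienone; the new quaternary carbinol carbon forms without control, which is harmless because it is planarised in step 8.

Step 7
Reactants: 16 quinol angelate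
Product: 17 spiro ether (2S,4R)-2-(2-hydroxypropan-2-yl)-7-[(4-methoxybenzyl)oxy]-8-methyl-5-methylidene-9-oxo-1-oxaspiro[5.5]undeca-7,10-dien-4-yl angelate
Conditions: PPTS (0.2 equiv), CH2Cl2, 0 °C → rt
Reagents that add atoms: none
Why: Acid-catalysed intramolecular epoxide opening, in which the tertiary quinol hydroxyl should attack the secondary epoxide carbon in 6-exo-tet SN2 fashion, closing the oxane, releasing the tertiary alcohol and inverting the (R)-epoxide carbon to the (S)-configured C2.

Step 8
Reactants: 17 spiro ether
Product: 19 target benzoxepine, via spiro hydroxydienone 18 (not isolated)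
Conditions: TFA/CH2Cl2 (1:4), pentamethylbenzene (5 equiv), 0 °C → rt, argon; pH 7 buffer work-up
Reagents that add atoms: none
Why: Dienone–phenol (quinol ether) rearrangement: TFA should first transfer the 4-methoxybenzyl cation from the vinylogous ester to pentamethylbenzene, then protonate hydroxydienone 18 and trigger a suprafacial [1,2]-shift of the alkenyl carbon C5 from the spiro carbon to the adjacent unsubstituted ring CH, which then loses its proton to aromatise. The closest known reaction type is the acid-mediated rearrangement of 4-alkoxy-4-alkyl cyclohexadienones and spirodienones to ring-enlarged hydroquinone monoethers (spirolactone to 6-hydroxydihydrocoumarin, spiro[5.5]undecadienone to benzosuberanol). No ring is closed anew: the six-membered oxane (O1, C2, C3, C4, C5, spiro carbon) is enlarged to the seven-membered oxepine because the former dienone CH (C5a) comes to lie between C5 and the oxygen-bearing carbon (C9a). No stereocentre is created; C2 and C4 are untouched and the stereogenic spiro carbon becomes aromatic, so both spiro epimers converge. The step needs C-migration over O-migration, secured because keeping O1 on the cationic carbon gives an oxocarbenium ion and the sp2 carbon C5 migrates readily; it also needs migration to the CH and not to the oxygenated neighbour, secured because only the CH terminus can lose a proton to aromatise while the oxygenated carbon is the stabilised end of the vinylogous acid.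

**Compound list**

1 | 2-methylresorcinol | Cc1c(O)cccc1O | starting material
2 | 4-methoxybenzyl chloride | COc1ccc(CCl)cc1 | starting material
3 | 3-[(4-methoxybenzyl)oxy]-2-methylphenol | Cc1c(O)cccc1OCc1ccc(OC)cc1 | intermediate
4 | potassium nitrosodisulfonate (Fremy's salt) | [K+].[K+].[O]N(S(=O)(=O)[O-])S(=O)(=O)[O-] | starting material
5 | 2-[(4-methoxybenzyl)oxy]-3-methyl-1,4-benzoquinone | O=C1C=CC(=O)C(C)=C1OCc1ccc(OC)cc1 | intermediate
6 | 2-bromoacrolein | C=C(Br)C=O | starting material
7 | (−)-B-allyldiisopinocampheylborane (from (−)-α-pinene) | C=CCB([C@H]1C[C@H]2C[C@H](C2(C)C)[C@@H]1C)[C@H]1C[C@H]2C[C@H](C2(C)C)[C@@H]1C | starting material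
8 | (3R)-2-bromohexa-1,5-dien-3-ol | C=C(Br)[C@H](O)CC=C | intermediate
9 | 2-methyl-2-butene | CC=C(C)C | starting material
10 | (3R)-2-bromo-6-methylhepta-1,5-dien-3-ol | C=C(Br)[C@H](O)CC=C(C)C | intermediate
11 | potassium peroxymonosulfate (active component of Oxone) | [K+].[O-]S(=O)(=O)OO | starting material
12 | (2R)-3-bromo-1-[(2R)-3,3-dimethyloxiran-2-yl]but-3-en-2-ol | C=C(Br)[C@H](O)C[C@H]1OC1(C)C | intermediate
13 | angelic anhydride, (2Z)-2-methylbut-2-enoic anhydride | C/C=C(/C)C(=O)OC(=O)/C(C)=C\C | starting material
14 | lithium (2R)-1-[(2R)-3,3-dimethyloxiran-2-yl]-3-lithiobut-3-en-2-olate | C=C([Li])[C@H](O[Li])C[C@H]1OC1(C)C | intermediate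
15 | dilithium dialkoxide of the quinol adduct of 14 and 5 (epimers at the ring carbinol carbon) | C=C([C@H](O[Li])C[C@H]1OC1(C)C)C1(O[Li])C=CC(=O)C(C)=C1OCc1ccc(OC)cc1 | intermediate
16 | (2R)-1-[(2R)-3,3-dimethyloxiran-2-yl]-3-{1-hydroxy-2-[(4-methoxybenzyl)oxy]-3-methyl-4-oxocyclohexa-2,5-dien-1-yl}but-3-en-2-yl (2Z)-2-methylbut-2-enoate (epimers at ring C1) | C/C=C(/C)C(=O)O[C@H](C[C@H]1OC1(C)C)C(=C)C1(O)C=CC(=O)C(C)=C1OCc1ccc(OC)cc1 | intermediate
17 | (2S,4R)-2-(2-hydroxypropan-2-yl)-7-[(4-methoxybenzyl)oxy]-8-methyl-5-methylidene-9-oxo-1-oxaspiro[5.5]undeca-7,10-dien-4-yl (2Z)-2-methylbut-2-enoate (epimers at the spiro carbon) | C=C1C2(C=CC(=O)C(C)=C2OCc2ccc(OC)cc2)O[C@H](C(C)(C)O)C[C@H]1OC(=O)/C(C)=C\C | intermediate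
18 | (2S,4R)-7-hydroxy-2-(2-hydroxypropan-2-yl)-8-methyl-5-methylidene-9-oxo-1-oxaspiro[5.5]undeca-7,10-dien-4-yl (2Z)-2-methylbut-2-enoate (epimers at the spiro carbon) | C=C1C2(C=CC(=O)C(C)=C2O)O[C@H](C(C)(C)O)C[C@H]1OC(=O)/C(C)=C\C | intermediate
19 | (2S,4R)-7,9-dihydroxy-2-(2-hydroxypropan-2-yl)-8-methyl-5-methylidene-2,3,4,5-tetrahydro-1-benzoxepin-4-yl (2Z)-2-methylbut-2-enoate | C=C1c2cc(O)c(C)c(O)c2O[C@H](C(C)(C)O)C[C@H]1OC(=O)/C(C)=C\C | target

Total steps: 8. Longest linear sequence: 6 (steps 3–8); steps 1–2 form the convergent quinone branch.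

**Steps most likely to fail**

Step 8. What may go wrong: benzylation of the electron-rich hydroxyquinol (or of 18) by the liberated 4-methoxybenzyl cation despite the scavenger, and solvolysis of the tertiary alcohol during the longer acid exposure that the doubly oxygen-stabilised dienone may need. The fallback separates deprotection from rearrangement by using an allyl group in place of PMB. It sets out from 1: alkylation with allyl bromide (K2CO3, acetone) should give 3-(allyloxy)-2-methylphenol F1, and Fremy's salt should give 2-(allyloxy)-3-methyl-1,4-benzoquinone F2. The addition/angeloylation of step 6 with 12 and 13 should then give the allyl quinol angelate F3, and PPTS should close the allyl spiro ether F4. Pd(PPh3)4/morpholine in THF should remove the allyl group from the vinylogous ester, while the hindered secondary angelate beside the spiro carbon should not ionise. This comes back to the route at 18, now isolated, which is rearranged to 19 with BF3·OEt2 in CH2Cl2 at low temperature, with no carbocation source present.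

Step 6. What may go wrong: electron transfer from the dilithio reagent to the quinone in competition with 1,2-addition, unselective acylation of the two lithium alkoxides, and base-induced Z-to-E isomerisation of the angelate in the one-pot protocol. The fallback separates addition from acylation. It sets out from 12 and 5: the addition is run as before but quenched at −78 °C with AcOH in THF, without anhydride, to give the quinol diol F5. Its secondary allylic hydroxyl is then esterified at once under Yamaguchi conditions (angelic acid, 2,4,6-trichlorobenzoyl chloride, Et3N, toluene), the tertiary quinol hydroxyl being too hindered to react. This comes back to the route at 16.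

Step 7. What may go wrong: participation of the angelate carbonyl in the opening of the acid-activated epoxide (acyloxonium formation with acyl migration), in competition with the 6-exo attack of the hindered quinol hydroxyl. The fallback closes the oxane before the ester is present. It sets out from 12: silylation (TBSCl, imidazole, DMF) should give the silyl ether F6, and Br–Li exchange (t-BuLi, 2 equiv, −78 °C, used at once) followed by addition to 5 should give the silyl quinol F7. PPTS should then close the silyl spiro ether F8 with a non-participating group on the C4 oxygen, and HF·pyridine should give the spiro alcohol F9. Immediate Yamaguchi esterification with angelic acid comes back to the route at 17.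

**Further compounds**

F1 | step 8 | 3-(allyloxy)-2-methylphenol | Cc1c(O)cccc1OCC=C
F2 | step 8 | 2-(allyloxy)-3-methyl-1,4-benzoquinone | O=C1C=CC(=O)C(C)=C1OCC=C
F3 | step 8 | (2R)-1-[(2R)-3,3-dimethyloxiran-2-yl]-3-[1-hydroxy-3-methyl-4-oxo-2-(prop-2-en-1-yloxy)cyclohexa-2,5-dien-1-yl]but-3-en-2-yl (2Z)-2-methylbut-2-enoate | C/C=C(/C)C(=O)O[C@H](C[C@H]1OC1(C)C)C(=C)C1(O)C=CC(=O)C(C)=C1OCC=C
F4 | step 8 | (2S,4R)-2-(2-hydroxypropan-2-yl)-8-methyl-5-methylidene-9-oxo-7-(prop-2-en-1-yloxy)-1-oxaspiro[5.5]undeca-7,10-dien-4-yl (2Z)-2-methylbut-2-enoate | C=C1C2(C=CC(=O)C(C)=C2OCC=C)O[C@H](C(C)(C)O)C[C@H]1OC(=O)/C(C)=C\C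
F5 | step 6 | 4-{(3R)-4-[(2R)-3,3-dimethyloxiran-2-yl]-3-hydroxybut-1-en-2-yl}-4-hydroxy-3-[(4-methoxybenzyl)oxy]-2-methylcyclohexa-2,5-dien-1-one | C=C([C@H](O)C[C@H]1OC1(C)C)C1(O)C=CC(=O)C(C)=C1OCc1ccc(OC)cc1
F6 | step 7 | {[(2R)-3-bromo-1-[(2R)-3,3-dimethyloxiran-2-yl]but-3-en-2-yl]oxy}(tert-butyl)dimethylsilane | C=C(Br)[C@H](O[Si](C)(C)C(C)(C)C)C[C@H]1OC1(C)C
F7 | step 7 | 4-{(3R)-3-[(tert-butyldimethylsilyl)oxy]-4-[(2R)-3,3-dimethyloxiran-2-yl]but-1-en-2-yl}-4-hydroxy-3-[(4-methoxybenzyl)oxy]-2-methylcyclohexa-2,5-dien-1-one | C=C([C@H](O[Si](C)(C)C(C)(C)C)C[C@H]1OC1(C)C)C1(O)C=CC(=O)C(C)=C1OCc1ccc(OC)cc1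
F8 | step 7 | (2S,4R)-4-[(tert-butyldimethylsilyl)oxy]-2-(2-hydroxypropan-2-yl)-7-[(4-methoxybenzyl)oxy]-8-methyl-5-methylidene-1-oxaspiro[5.5]undeca-7,10-dien-9-one | C=C1C2(C=CC(=O)C(C)=C2OCc2ccc(OC)cc2)O[C@H](C(C)(C)O)C[C@H]1O[Si](C)(C)C(C)(C)C
F9 | step 7 | (2S,4R)-4-hydroxy-2-(2-hydroxypropan-2-yl)-7-[(4-methoxybenzyl)oxy]-8-methyl-5-methylidene-1-oxaspiro[5.5]undeca-7,10-dien-9-one | C=C1C2(C=CC(=O)C(C)=C2OCc2ccc(OC)cc2)O[C@H](C(C)(C)O)C[C@H]1O
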